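The data stem from a simulated flask with made-up constants; noise was put on by code.

I decide to count E as one counts functional groups in a step-growth batch, with 2 E lost for every Q formed, and to test that count on this flask's own readings.

- spring: Z 0.51 M; E 1.3 equiv; D 3 equiv; the very flask that is asked about, followed so far
- flask: Z 0.51 M; E 1.30 equiv; D 3.00 equiv; time 2.5 d

spring run (percent of the Z charged)

| time / h | Q / % | Z / % |
|---|---|---|
| 2.00 | 17.8 | 81.3 |
| 6.00 | 35.8 | 62.9 |
| 10.0 | 46.5 | 54.1 |
| 15.0 | 52.7 | 45.9 |
| 25.0 | 60.0 | 39.9 |
| 30.0 | 60.8 | 39.2 |

(scatter of a reading: 1 percentage point)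

- solid, in amounts per volume of the solution: D
- the numbers in the tables scatter with a standard deviation of 1 percentage point
- at the start none of D is in solution

- how much Q the flask holds at 2.5 d, in percent of the Z charged
- how much Z the flask holds at 2.5 d, in percent of the Z charged

If the rate is a constant times [Z][E], and [E] is its charge minus 2[Q], the rate integrates in closed form: the logarithm of the growth of [Z]/[E] rises in a straight line with time. The table gives that constant, already multiplied by the charged [Z], from three readings, on a one-for-one count and on mine.

| time | Q | one E per Q | two E per Q |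
|---|---|---|---|
| 2.00 h | 17.8% | 0.0813 h⁻¹ | 0.0886 h⁻¹ |
| 10.0 h | 46.5% | 0.0609 h⁻¹ | 0.0902 h⁻¹ |
| 30.0 h | 60.8% | 0.0340 h⁻¹ | 0.0858 h⁻¹ |

The one-for-one constant falls while mine stays level, so I keep the count and take the mean, 0.0872 h⁻¹. The count puts a ceiling on Q at 65.0% of the Z charged, half the equivalents of E. My first way, the closed form run out to 2.5 d, gives Q 64.4% and Z 35.6%. My second way leaves the count out: if the gap to a plateau shrinks by one factor per equal step of time, the readings at 2.00 h, 6.00 h and 10.0 h put the plateau at Q 62.2%, so Z 37.8%. The two part by 2.2 percentage points, and I hold the second way the weaker, since it hangs on a difference of rises of 7.3 points between readings that scatter by 1 point, so I commit to the count.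

The forecast gives Q 62% (60% to 67%) and Z 38% (33% to 40%), reading a stall, “either passivation of the solid base or an equilibrium”; its number is what one gets by taking the last reading over, and its Q lies below mine.

    D ⇌ L, rate k1*(cs1 - [L]) while solid is left; crystals form when [L] > cs1 (solubility = 37.0 mM, k = 2.59 × 10⁻⁵ s⁻¹)
    X + L ⇌ J, settled at all times (K = 3.37 M⁻¹)
    E + X ⇌ G, settled at all times (K = 348 M⁻¹)
    Z + E → X + Q (k = 4.66 × 10⁻⁵ M⁻¹ s⁻¹)

This flask holds Q 67.3% and Z 32.7% at 2.5 d, which puts Q 2.3 points above my ceiling. In this flask the half-life of Z by Z + E → X + Q is 0.54 d at 0.222 d, short against 2.5 d, and 8.1 d at the asked time, long against it, with free E, the limiting reagent, down to 3.2% of its charge against 33% of Z. The neighbouring flask, like this one but with 0.520 equiv of E, whose ceiling by the same count is 26.0%, holds Q 30.5% at 2.50 d.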